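Count in equivalents: the bench debit subtracts one equivalent of starting material for each equivalent of protic impurity, and the flasks below differ in the impurity charge.

| flask | starting material | fresh partner | coupling partner | protic impurity | time | remark |
|---|---|---|---|---|---|---|
| south | 0.67 M | 0.871 M | 0.704 M (in portions, 2) | 0.0300 M | 20 h | the portions of coupling partner follow each other after 10 h, the first at the start |
| south-east | 0.67 M | 0.871 M | 0.704 M (in portions, 2) | 0.100 M | 20 h | the portions of coupling partner follow each other after 10 h, the first at the start |
| west | 0.67 M | 0.871 M | 0.704 M (in portions, 2) | 0.300 M | 20 h | the portions of coupling partner follow each other after 10 h, the first at the start |
| south-west | 0.67 M | 0.871 M | 0.704 M (in portions, 2) | 1.00 M | 20 h | the portions of coupling partner follow each other after 10 h, the first at the start |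
| north-east | 0.67 M | 0.871 M | 0.704 M (in portions, 2) | 2.50 M | 20 h | the portions of coupling partner follow each other after 10 h, the first at the start |

    starting material + coupling partner → open intermediate (k1 = 0.00312 /M/min)
    coupling partner + fresh partner → second intermediate (k2 = 0.0174 /M/min)
    open intermediate + second intermediate → target (k3 = 7.91 × 10⁻⁴ /M/min)
    starting material + open intermediate → side product (k4 = 6.87 × 10⁻⁴ /M/min)
    starting material + protic impurity → quenched substrate (k5 = 0.0701 /M/min)

- a species is counted by the starting material in it: one side product counts as two
- "hardly changes" means that all values lie within two and a half points (for a concentration: within two and a half percent of the largest)
- run time (south): 20 h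

* amount of open intermediate at the end, in percent of the starting material charged for south, south-east, west, south-west, north-east, in this order
* how the row runs (falls all the way / rises, then falls / hardly changes / rises all the way / falls, then rises)

The debit is fair in south. The impurity's pseudo-first-order half-life against the charged starting material is 14.8 min, shorter than the 0.76 h of coupling partner, so the quench finishes first and leaves 95.5% of the charge.

Coupling partner then has two exits, and at equal concentrations fresh partner is favoured by a selectivity factor of 5.58. With the south charges as they stand, starting material takes 11.6% of the coupling partner. Put that back in: over the run the mean fresh partner falls to 64.3% of its charge and the mean starting material to 89.4%. Going round once more gives 16.1%. This second-round value is the capture share, the part of the coupling partner that starting material wins from fresh partner. In south it means 16.9% of the starting material charged becomes open intermediate. Give that open intermediate about 10 h of life under steps 3 and 4, with the uncaptured coupling partner standing as second intermediate, and 59.0% remains, so I expect 9.98% at the end.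

The debit stops working at an impurity-to-charge ratio of one. West stands below that at 0.448, but south-west stands above it at 1.49, and there the subtraction comes out below zero. There the contest becomes step 1 against step 5 for each starting material. Taking the first portion and the mean impurity, capture gets 2.36% in south-west and 0.724% in north-east, before any drain. I therefore expect the row to fall throughout.

The forecast gives 9.8%, 9.1%, 7.3%, 1.5% and 0.45%, a row that falls all the way, holding that at high impurity “almost none survives to form open intermediate”. The simulation gives 10.1%, 9.58%, 7.55%, 1.14% and 0.424%, a row that falls all the way.

In south the quench ran first, with its turnover midpoint at 0.251 h, while step 2 had 43% of its turnover behind it by 2.00 h. Step 1 reached its midpoint at 10.3 h, just after the second portion, and at the end open intermediate was made at 0.119 of the rate it was used up. Counting open intermediate, target and each side product once, south made 17.2%, against 16.9% from the capture share. For west, the first round gives 7.08% and the second 10.2%, or 10.7% of the charge; the west flask, counted the same way, made 11.6%.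

The rate constants stand for no real mixture; the flask was simulated.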